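The quinone ring is numbered C1 (carbonyl between the methoxy carbon C2 and the pentacosyl carbon C6), C3 (H), C4 (second carbonyl), C5 (methyl). The route disconnects ring bond C1–C6 of a resorcylate. The key step exploits the fact that the C2 and C4 oxygens are both meta to chain carbon C6 and that C5 carries a methyl, the pattern of a folded tetraketide. One base-mediated aldol condensation of a linear methyl 3,5,7-triketo ester closes the six-membered carbocycle and sets chain, methyl and both oxygens at once, without aromatic substitution. The precursor is that open-chain triketo ester, its chain-bearing ketone being the former carboxyl carbon of hexacosanoic acid.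

Key step: step 4

Remark: the target has no stereocentre, so 9 (racemic, epimerisable methine) and 10 (diastereomer mixture) are carried as mixtures; long chains are written in SMILES as blocks of five carbons joined by explicit single bonds.

Step 1
Reactants: 1 methyl acetoacetate; 2 methyl propanoate
Product: 4 methyl 3,5-dioxoheptanoate, via dilithium dienolate of methyl acetoacetate 3 (not isolated)
Conditions: 1 (2.2 equiv), LiN(iPr)2 (4.4 equiv), THF, −78→0 °C; then 2 (1.0 equiv), 0 °C→rt; aq. HCl
Reagents that add atoms: none
Why: Claisen-type C-acylation of the acetoacetate dianion at its terminal carbon by an ester is a standard entry to 3,5-diketo esters, and the second equivalent of dianion takes up the acidic proton of the product so that the acylation should run to completion.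

Step 2
Reactants: 5 hexacosanoic acid
Product: 7 N-methoxy-N-methylhexacosanamide, via 1-hexacosanoylimidazole 6 (not isolated)
Conditions: 1,1'-carbonyldiimidazole (CDI, 1.2 equiv), THF, 50 °C; then MeNH(OMe)·HCl (1.5 equiv), 50 °C
Reagents that add atoms: N,O-dimethylhydroxylamine hydrochloride, CNOC.Cl
Why: activation of the acid as the acyl imidazolide followed by aminolysis is the standard Weinreb amide synthesis, chosen because this amide acylates a carbanion only once through a stable chelate and is less prone to α-deprotonation than the methyl ester.

Step 3
Reactants: 4 methyl 3,5-dioxoheptanoate; 7 N-methoxy-N-methylhexacosanamide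
Product: 9 methyl 6-methyl-3,5,7-trioxodotriacontanoate, via trilithium trienolate of methyl 3,5-dioxoheptanoate 8 (not isolated)
Conditions: 4 (1.5 equiv), LiN(iPr)2 (4.5 equiv), THF, −78→0 °C; then 7 in THF, 0 °C→rt; cold 1 M HCl
Reagents that add atoms: none
Why: Claisen-type acylation of a diketo ester trianion takes place at the carbanion formed last (chain C6, the methylene of the ethyl ketone), and the chelated adduct of the Weinreb amide persists until the acidic quench, so neither proton transfer to the product nor a second acylation should intervene; the new methine is racemic and epimerisable, which is of no consequence.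

Step 4
Reactants: 9 methyl 6-methyl-3,5,7-trioxodotriacontanoate
Product: 11 methyl 2,4-dihydroxy-5-methyl-6-pentacosylbenzoate, via cyclic aldol 10 (not isolated)
Conditions: K2CO3 (3 equiv), MeOH/THF 1:1, 0 °C→rt; then HCl in MeOH, rt
Reagents that add atoms: none
Why: Carbonate in methanol ionises the chain C4 methylene first (it lies between two ketones) and then, reversibly, the less acidic ester α-methylene (chain C2); that carbanion adds to the chain C7 ketone, which the C6 methyl keeps largely in the keto form, giving aldol 10, and acid then eliminates water while the two remaining ring ketones enolise to resorcylate 11. The closest known reaction type is the base-mediated intramolecular aldol condensation of 3,5,7-triketo esters to resorcylates, the laboratory counterpart of polyketide aromatisation. The six-membered carbocycle closes in the 6-(enolendo)-exo-trig mode, and the chain C2–C7 bond formed is ring bond C1–C6 of the target. No stereocentre remains, since those of 10 vanish on aromatisation. The step needs chemoselectivity for this aldol over Claisen closure of C6 onto the ester, lactonisation to a 4-hydroxy-2-pyranone, O-cyclisation to a 4-pyranone and the aldol of chain C8 onto C3. The substrate secures it because C2 is the only doubly activated carbon that can reach a ketone through a six-membered transition state, the C6 methyl would make the Claisen product a quaternary, non-aromatisable triketone that reverts, C8 is not ionised by carbonate, and acid is withheld until the ring has closed; methanol as solvent makes ester exchange degenerate.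

Step 5
Reactants: 11 methyl 2,4-dihydroxy-5-methyl-6-pentacosylbenzoate
Product: 13 4-methyl-5-pentacosylbenzene-1,3-diol, via 2,4-dihydroxy-5-methyl-6-pentacosylbenzoic acid 12 (not isolated)
Conditions: KOH (10 equiv), EtOH/H2O 3:1, reflux, Ar; then aq. HCl to pH 1, 80 °C
Reagents that add atoms: none
Why: saponification of the salicylate-type ester followed by protodecarboxylation of the 2,4-dihydroxybenzoic acid, which loses CO2 readily by ipso-protonation of the electron-rich ring, is the standard conversion of a resorcylate into its resorcinol.

Step 6
Reactants: 13 4-methyl-5-pentacosylbenzene-1,3-diol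
Product: 14 2-hydroxy-5-methyl-6-pentacosyl-1,4-benzoquinone
Conditions: (KSO3)2NO (2.5 equiv), KH2PO4, methyltrioctylammonium chloride (cat.), CH2Cl2/H2O, rt
Reagents that add atoms: potassium nitrosodisulfonate (Fremy's salt), [K+].[K+].[O]N(S(=O)(=O)[O-])S(=O)(=O)[O-]
Why: Teuber oxidation, in which the phenoxyl radical of the C4 hydroxyl is captured by a second nitrosodisulfonate radical at the free para carbon C1 and loss of imidodisulfonate gives the para-quinone with the C2 hydroxyl retained; the position para to the C2 hydroxyl is blocked by the C5 methyl, and the phase-transfer salt should bring the oxidant to the lipophilic substrate.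

Step 7
Reactants: 14 2-hydroxy-5-methyl-6-pentacosyl-1,4-benzoquinone
Product: 15 2-methoxy-5-methyl-6-pentacosyl-1,4-benzoquinone
Conditions: MeOH, H2SO4 (cat.), CH2Cl2, rt
Reagents that add atoms: methanol, CO
Why: acid-catalysed etherification of the hydroxyquinone, a vinylogous carboxylic acid, by addition–elimination of methanol at C2; acidic methanol should equilibrate any 4-methoxy-1,2-quinone isomer to the more stable 2-methoxy-1,4-quinone, and the C4 carbonyl is shielded by the C5 methyl.

Compound list
1 | methyl acetoacetate | CC(=O)CC(=O)OC | starting material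
2 | methyl propanoate | CCC(=O)OC | starting material
3 | dilithium dienolate of methyl acetoacetate | [Li+].[Li+].C=C([O-])C=C([O-])OC | intermediate
4 | methyl 3,5-dioxoheptanoate | CCC(=O)CC(=O)CC(=O)OC | intermediate
5 | hexacosanoic acid | OC(=O)CCCCC-CCCCC-CCCCC-CCCCC-CCCCC | starting material
6 | 1-hexacosanoylimidazole | O=C(CCCCC-CCCCC-CCCCC-CCCCC-CCCCC)n1ccnc1 | intermediate
7 | N-methoxy-N-methylhexacosanamide | CON(C)C(=O)CCCCC-CCCCC-CCCCC-CCCCC-CCCCC | intermediate
8 | trilithium trienolate of methyl 3,5-dioxoheptanoate | [Li+].[Li+].[Li+].CC=C([O-])C=C([O-])C=C([O-])OC | intermediate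
9 | methyl 6-methyl-3,5,7-trioxodotriacontanoate (racemic at the methyl-bearing carbon; keto–enol mixture) | COC(=O)CC(=O)CC(=O)C(C)C(=O)CCCCC-CCCCC-CCCCC-CCCCC-CCCCC | intermediate
10 | methyl 2-hydroxy-3-methyl-4,6-dioxo-2-pentacosylcyclohexane-1-carboxylate (cyclic aldol, diastereomer mixture) | COC(=O)C1C(=O)CC(=O)C(C)C1(O)CCCCC-CCCCC-CCCCC-CCCCC-CCCCC | intermediate
11 | methyl 2,4-dihydroxy-5-methyl-6-pentacosylbenzoate | COC(=O)c1c(O)cc(O)c(C)c1CCCCC-CCCCC-CCCCC-CCCCC-CCCCC | intermediate
12 | 2,4-dihydroxy-5-methyl-6-pentacosylbenzoic acid | OC(=O)c1c(O)cc(O)c(C)c1CCCCC-CCCCC-CCCCC-CCCCC-CCCCC | intermediate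
13 | 4-methyl-5-pentacosylbenzene-1,3-diol | Cc1c(O)cc(O)cc1CCCCC-CCCCC-CCCCC-CCCCC-CCCCC | intermediate
14 | 2-hydroxy-5-methyl-6-pentacosyl-1,4-benzoquinone | CC1=C(CCCCC-CCCCC-CCCCC-CCCCC-CCCCC)C(=O)C(O)=CC1=O | intermediate
15 | 2-methoxy-5-methyl-6-pentacosyl-1,4-benzoquinone (CNP0536469.0) | CCCCC-CCCCC-CCCCC-CCCCC-CCCCC-C1=C(C)C(=O)C=C(OC)C1=O | target

Total step count: 7. Longest linear sequence: 6 steps (1 → 4 → 9 → 11 → 13 → 14 → 15; the branch from 5 through 7 is equally long).

Steps most likely to fail

Step 4. Oxygen cyclisation (lactonisation of the C5 enol onto the ester, or pyranone formation during acidification) may outrun carbon–carbon bond formation, or the chain-bearing ketone may sit as an unreactive enolate. The fallback sets out from 7 and returns at 13, replacing steps 3 to 5 by a Michael–Claisen annulation and dehydrogenation. Reduction of 7 with LiAlH4 in THF at 0 °C should give hexacosanal F1. Wittig olefination with 3-(triphenylphosphoranylidene)butan-2-one in toluene at reflux should give (E)-3-methylnonacos-3-en-2-one F2. Dimethyl malonate and NaOMe in MeOH at reflux should add to the enone to give dimethyl 2-(3-methyl-2-oxononacosan-4-yl)propanedioate F3 (not isolated), whose methyl ketone enolate closes onto one ester to give methyl 5-methyl-2,4-dioxo-6-pentacosylcyclohexane-1-carboxylate F4. Bromine (1 equiv) in DMF at 0 °C, then heating to 150 °C, should dehydrogenate F4 to 11 in the flask, where bromide demethylates the ester and 12 loses CO2, giving 13.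

Step 3. The third deprotonation at the ethyl methylene may stay incomplete, or the waxy amide may react sluggishly with the aggregated trianion. The fallback sets out from 7 (with commercial 2,2,6-trimethyl-4H-1,3-dioxin-4-one as the new partner) and returns at 9; it replaces the trianion by a dianion whose ester is masked. The dioxinone is deprotonated with LiN(SiMe3)2 in THF at −78 °C and acylated with propanoyl chloride to give 2,2-dimethyl-6-(2-oxobutyl)-4H-1,3-dioxin-4-one F5. Its dianion (LiN(iPr)2, 2.2 equiv, THF, −78 °C) is acylated at the terminal methylene by 7 to give 2,2-dimethyl-6-(3-methyl-2,4-dioxononacosyl)-4H-1,3-dioxin-4-one F6. Heating F6 in toluene/MeOH at 110 °C extrudes acetone to the acylketene 6-methyldotriacont-1-ene-1,3,5,7-tetrone F7 (not isolated), which methanol traps as 9.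

Step 6. Transfer of the water-soluble oxidant to the waxy resorcinol may be poor, and the hydroxyquinone with its free C3–H may be oxidised further or dimerise before isolation. The fallback sets out from 13 and returns at 15, reversing the order of methylation and oxidation so that no free hydroxyquinone is handled. Dimethyl sulfate (1 equiv) and K2CO3 in acetone at rt should methylate the less hindered hydroxyl (the one remote from the methyl) to give 5-methoxy-2-methyl-3-pentacosylphenol F8, separated by chromatography from dimethyl ether and recovered 13. Oxidation of F8 with Co(salen) under O2 in DMF at rt, para to the remaining hydroxyl, should give 15 directly.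

Further compounds
F1 | step 4 | hexacosanal | CCCCC-CCCCC-CCCCC-CCCCC-CCCCC-C=O
F2 | step 4 | (E)-3-methylnonacos-3-en-2-one | CC(=O)/C(C)=C/CCCCC-CCCCC-CCCCC-CCCCC-CCCCC
F3 | step 4 | dimethyl 2-(3-methyl-2-oxononacosan-4-yl)propanedioate (diastereomer mixture, not isolated) | COC(=O)C(C(=O)OC)C(CCCCC-CCCCC-CCCCC-CCCCC-CCCCC)C(C)C(C)=O
F4 | step 4 | methyl 5-methyl-2,4-dioxo-6-pentacosylcyclohexane-1-carboxylate (diastereomer mixture) | COC(=O)C1C(=O)CC(=O)C(C)C1CCCCC-CCCCC-CCCCC-CCCCC-CCCCC
F5 | step 3 | 2,2-dimethyl-6-(2-oxobutyl)-4H-1,3-dioxin-4-one | CCC(=O)CC1=CC(=O)OC(C)(C)O1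
F6 | step 3 | 2,2-dimethyl-6-(3-methyl-2,4-dioxononacosyl)-4H-1,3-dioxin-4-one (racemic) | CC1(C)OC(=O)C=C(CC(=O)C(C)C(=O)CCCCC-CCCCC-CCCCC-CCCCC-CCCCC)O1
F7 | step 3 | 6-methyldotriacont-1-ene-1,3,5,7-tetrone (acylketene, not isolated) | O=C=CC(=O)CC(=O)C(C)C(=O)CCCCC-CCCCC-CCCCC-CCCCC-CCCCC
F8 | step 6 | 5-methoxy-2-methyl-3-pentacosylphenol | COc1cc(O)c(C)c(CCCCC-CCCCC-CCCCC-CCCCC-CCCCC)c1
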